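**Retrosynthetic overview** (ent-kaurane locants: ring A = C1–C5, C10; ring C = C8, C9, C11–C14; ring D = C8, C13–C16)
1. Target ⇐ its dimethyl ester; ring D is closed last by 5-exo addition of a vinyl radical (2-bromoallyl arm on C8) to a ring C enone (C13–C16 bond).
2. The C8 quaternary aldehyde ⇐ allylation of a ring C keto aldehyde with 2,3-dibromopropene, anti to ring A on C9; the enone by dehydrogenation.
3. Key disconnection: the C11–O bond of an allyl alkenyl ether joining a ring A allylic alcohol to a ring C enol triflate; its [3,3] shift then gives the C9–C10 bond, the C11 ketone and quaternary C10 by chirality transfer.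
4. Ring A alcohol ⇐ Diels–Alder (bis-siloxy diene from acetylacetone + citraconic anhydride), diester, catalyst-controlled enone reduction that also resolves the racemate; ring C triflate ⇐ cyclohexenone, dithiane 1,4-addition, enolate triflation.
5. Ring order: A (Diels–Alder), C (taken from cyclohexenone), D (last).

Conventions: racemic compounds (4–7, 12, 13) are drawn as the enantiomer that is carried on; 14–17 are mixtures of both epimers at C8, which is re-set in step 8.
Assumption: step 3 gives at most half of the racemate as 8; the diastereomer from the other enantiomer is discarded.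

Step 1
Reactants: 1 pentane-2,4-dione; 2 citraconic anhydride (3-methylfuran-2,5-dione)
Product: 5 rac-(3aR,7aS)-3a,7-dimethyl-3a,7a-dihydro-2-benzofuran-1,3,5(4H)-trione, via bis-siloxy diene 3 (not isolated), via cycloadduct 4 (not isolated)
Conditions: TMSOTf (2.2 equiv), Et3N, Et2O, 0 °C; filter, evaporate; 2, PhMe, 80 °C; then 1 M HCl, THF, rt
Reagents that add atoms: none
Why: Diels–Alder reaction of the electron-rich bis-siloxy diene with citraconic anhydride, in which the free CH2 terminus bonds to the methyl-bearing alkene carbon (so no two fully substituted carbons are joined) and suprafacial addition fixes the cis C4-methyl/C5-H relationship (racemic), followed by acid hydrolysis and β-elimination of silanol to the enone.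

Step 2
Reactants: 5 rac-(3aR,7aS)-3a,7-dimethyl-3a,7a-dihydro-2-benzofuran-1,3,5(4H)-trione
Product: 7 rac-dimethyl (1R,2S)-1,3-dimethyl-5-oxocyclohex-3-ene-1,2-dicarboxylate, via half ester 6 (not isolated)
Conditions: MeOH, 60 °C; evaporate; TMSCHN2, PhMe/MeOH, 0 °C
Reagents that add atoms: methanol CO; trimethylsilyldiazomethane C[Si](C)(C)C=[N+]=[N-]
Why: Anhydride alcoholysis at the less hindered carbonyl and O-methylation of the freed acid with a diazomethane equivalent, both base-free, so the cis C4/C5 relationship is kept.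

Step 3
Reactants: 7 rac-dimethyl (1R,2S)-1,3-dimethyl-5-oxocyclohex-3-ene-1,2-dicarboxylate
Product: 8 dimethyl (1R,2S,5R)-5-hydroxy-1,3-dimethylcyclohex-3-ene-1,2-dicarboxylate
Conditions: (S)-2-methyl-CBS-oxazaborolidine (0.2 equiv), catecholborane (1.5 equiv), PhMe, −78 °C; SiO2 chromatography
Reagents that add atoms: none
Why: Corey–Bakshi–Shibata reduction in which the catalyst (enone alkene as the large group) chooses the carbonyl face and makes the carbinol centre C2 (5R in the name) from both enantiomers of 7, so the (1R,2S)-enantiomer gives 8 with hydroxyl trans to both esters while the diastereomer from the other enantiomer is removed by chromatography.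

Step 4
Reactants: 9 cyclohex-2-en-1-one; 10 1,3-dithiane
Product: 13 rac-3-(1,3-dithian-2-yl)cyclohex-1-en-1-yl trifluoromethanesulfonate, via 2-lithio-1,3-dithiane 11 (not isolated), via lithium enolate 12 (not isolated)
Conditions: n-BuLi, THF, −30 °C; HMPA, then 9, −78 °C; PhNTf2, −78 °C → rt
Reagents that add atoms: N-phenylbis(trifluoromethanesulfonimide) O=S(=O)(N(c1ccccc1)S(=O)(=O)C(F)(F)F)C(F)(F)F
Why: Conjugate (1,4) addition of the lithiated dithiane (a masked formyl anion, steered to the β-carbon by HMPA) and O-sulfonylation of the regiodefined enolate give the enol triflate with its double bond towards C9; the new C8 centre is racemic and is re-set in step 8.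

Step 5
Reactants: 8 dimethyl (1R,2S,5R)-5-hydroxy-1,3-dimethylcyclohex-3-ene-1,2-dicarboxylate; 13 rac-3-(1,3-dithian-2-yl)cyclohex-1-en-1-yl trifluoromethanesulfonate
Product: 15 dimethyl (1R,2S,3S)-3-[(1R)-2-(1,3-dithian-2-yl)-6-oxocyclohexyl]-1,3-dimethylcyclohex-4-ene-1,2-dicarboxylate (both C8 epimers), via allyl alkenyl ether 14 (not isolated)
Conditions: 13 (1.3 equiv), Pd2(dba)3 (3 mol%), tBuBrettPhos (8 mol%), Cs2CO3, PhMe, 70 °C; filter through Celite; then 150 °C (sealed tube)
Reagents that add atoms: none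
Why: Proposed new method: palladium-catalysed C–O coupling of an enol triflate with a hindered secondary allylic alcohol run in tandem with a Claisen rearrangement, in which oxidative addition of 13 to zerovalent palladium, carbonate-assisted alkoxide exchange and C–O reductive elimination driven by the bulky biarylphosphine (outrunning β-hydride elimination) give ether 14, whose [3,3] shift moves oxygen from C2 to C11 and forms C9–C10 on the face that carried oxygen (1,3-chirality transfer sets quaternary C10, and the boat-like transition state, preferred because the chair would stack ring C over the axial C4 methyl, sets the natural C9); the closest known reactions are the palladium/biarylphosphine etherification of aryl halides with secondary alcohols and the copper-catalysed alkenyl iodide–allylic alcohol coupling/Claisen domino.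

Step 6
Reactants: 15 dimethyl (1R,2S,3S)-3-[(1R)-2-(1,3-dithian-2-yl)-6-oxocyclohexyl]-1,3-dimethylcyclohex-4-ene-1,2-dicarboxylate (both C8 epimers)
Product: 16 dimethyl (1R,2S,3S)-3-[(1R)-2-formyl-6-oxocyclohexyl]-1,3-dimethylcyclohex-4-ene-1,2-dicarboxylate (both C8 epimers)
Conditions: PhI(OCOCF3)2, MeCN/H2O (9:1), 0 °C
Reagents that add atoms: water O
Why: Oxidative hydrolysis of the dithioacetal by the trivalent iodine reagent (Stork–Zhao-type unmasking), which leaves ketone, alkene and esters alone and turns C8 into an epimerisable α-formyl centre.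

Step 7
Reactants: 16 dimethyl (1R,2S,3S)-3-[(1R)-2-formyl-6-oxocyclohexyl]-1,3-dimethylcyclohex-4-ene-1,2-dicarboxylate (both C8 epimers)
Product: 17 dimethyl (1R,2S,3S)-3-[(1R)-2-formyl-6-oxocyclohexyl]-1,3-dimethylcyclohexane-1,2-dicarboxylate (both C8 epimers)
Conditions: H2 (3 atm), Pd/C (10% Pd on carbon), EtOAc, rt
Reagents that add atoms: none
Why: Heterogeneous catalytic hydrogenation of the only C=C bond (the ring A alkene left by the Claisen shift); aldehyde, ketone and esters are inert here and no stereocentre is formed.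

Step 8
Reactants: 17 dimethyl (1R,2S,3S)-3-[(1R)-2-formyl-6-oxocyclohexyl]-1,3-dimethylcyclohexane-1,2-dicarboxylate (both C8 epimers); 18 2,3-dibromoprop-1-ene
Product: 21 dimethyl (1R,2S,3S)-3-[(1S,2R)-2-(2-bromoprop-2-en-1-yl)-2-formyl-6-oxocyclohexyl]-1,3-dimethylcyclohexane-1,2-dicarboxylate, via potassium enolate 19 (not isolated), via enol ether 20 (not isolated)
Conditions: t-BuOK (1.0 equiv), THF, −40 °C; 18, −40 → 0 °C; aqueous work-up; PhMe, 110 °C
Reagents that add atoms: none
Why: Enolate alkylation of an α-branched aldehyde with an allylic bromide, the O-alkylated enol ether converging on the same product by Claisen rearrangement on heating; allylic 1,3-strain holds the ring A substituent on C9 axial beside the enolate, so the allyl group enters anti to it and sets quaternary C8 (R) with the formyl group cis to ring A.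

Step 9
Reactants: 21 dimethyl (1R,2S,3S)-3-[(1S,2R)-2-(2-bromoprop-2-en-1-yl)-2-formyl-6-oxocyclohexyl]-1,3-dimethylcyclohexane-1,2-dicarboxylate
Product: 22 dimethyl (1R,2S,3S)-3-[(1S,6R)-6-(2-bromoprop-2-en-1-yl)-6-formyl-2-oxocyclohex-3-en-1-yl]-1,3-dimethylcyclohexane-1,2-dicarboxylate
Conditions: IBX (3 equiv), DMSO/PhMe, 75 °C
Reagents that add atoms: none
Why: IBX dehydrogenation of a ketone to its enone, which can only form across C12–C13 because C8 is quaternary and the C9 side offers no second hydrogen-bearing carbon.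

Step 10
Reactants: 22 dimethyl (1R,2S,3S)-3-[(1S,6R)-6-(2-bromoprop-2-en-1-yl)-6-formyl-2-oxocyclohex-3-en-1-yl]-1,3-dimethylcyclohexane-1,2-dicarboxylate
Product: 23 dimethyl (1R,2S,3S)-3-[(1R,2S,5S)-1-formyl-6-methylidene-3-oxobicyclo[3.2.1]octan-2-yl]-1,3-dimethylcyclohexane-1,2-dicarboxylate
Conditions: Bu3SnH (slow addition), AIBN (cat.), PhH, 80 °C
Reagents that add atoms: none
Why: Tin hydride-mediated 5-exo-trig cyclisation of the vinyl radical onto the enone β-carbon C13, possible only on the ring C face that carries the bromoallyl arm, so C13 (S) follows from C8 and ring D closes with the exocyclic methylene in place.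

Step 11
Reactants: 23 dimethyl (1R,2S,3S)-3-[(1R,2S,5S)-1-formyl-6-methylidene-3-oxobicyclo[3.2.1]octan-2-yl]-1,3-dimethylcyclohexane-1,2-dicarboxylate
Product: 24 (1R,2S,3S)-3-[(1R,2S,5S)-1-formyl-6-methylidene-3-oxobicyclo[3.2.1]octan-2-yl]-1,3-dimethylcyclohexane-1,2-dicarboxylic acid (target)
Conditions: LiSPr (6 equiv), HMPA, rt; then 1 M HCl
Reagents that add atoms: none
Why: SN2 dealkylation of both hindered methyl esters by thiolate attack at the methyl carbons (insensitive to crowding at the acyl carbons), mild enough to spare the non-enolisable aldehyde, the hindered C9–H next to the ketone and the exocyclic alkene.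

**Compound list**
1 | pentane-2,4-dione | CC(=O)CC(C)=O | starting material
2 | citraconic anhydride (3-methylfuran-2,5-dione) | CC1=CC(=O)OC1=O | starting material
3 | 2,4-bis(trimethylsilyloxy)penta-1,3-diene | C=C(O[Si](C)(C)C)C=C(C)O[Si](C)(C)C | intermediate
4 | cis-fused cycloadduct 3a,7-dimethyl-5,7-bis(trimethylsilyloxy)-3a,4,7,7a-tetrahydro-2-benzofuran-1,3-dione (racemic, C7 not assigned) | C[Si](C)(C)OC1(C)C=C(O[Si](C)(C)C)C[C@@]2(C)C(=O)OC(=O)[C@@H]12 | intermediate
5 | rac-(3aR,7aS)-3a,7-dimethyl-3a,7a-dihydro-2-benzofuran-1,3,5(4H)-trione | CC1=CC(=O)C[C@@]2(C)C(=O)OC(=O)[C@@H]12 | intermediate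
6 | rac-(1R,2S)-2-(methoxycarbonyl)-1,3-dimethyl-5-oxocyclohex-3-ene-1-carboxylic acid | CC1=CC(=O)C[C@@](C)(C(=O)O)[C@H]1C(=O)OC | intermediate
7 | rac-dimethyl (1R,2S)-1,3-dimethyl-5-oxocyclohex-3-ene-1,2-dicarboxylate | CC1=CC(=O)C[C@@](C)(C(=O)OC)[C@H]1C(=O)OC | intermediate
8 | dimethyl (1R,2S,5R)-5-hydroxy-1,3-dimethylcyclohex-3-ene-1,2-dicarboxylate | CC1=C[C@H](O)C[C@@](C)(C(=O)OC)[C@H]1C(=O)OC | intermediate
9 | cyclohex-2-en-1-one | O=C1C=CCCC1 | starting material
10 | 1,3-dithiane | C1CSCSC1 | starting material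
11 | 2-lithio-1,3-dithiane | [Li]C1SCCCS1 | intermediate
12 | lithium 3-(1,3-dithian-2-yl)cyclohex-1-en-1-olate (racemic) | [Li]OC1=CC(C2SCCCS2)CCC1 | intermediate
13 | rac-3-(1,3-dithian-2-yl)cyclohex-1-en-1-yl trifluoromethanesulfonate | O=S(=O)(OC1=CC(C2SCCCS2)CCC1)C(F)(F)F | intermediate
14 | dimethyl (1R,2S,5R)-5-{[3-(1,3-dithian-2-yl)cyclohex-1-en-1-yl]oxy}-1,3-dimethylcyclohex-3-ene-1,2-dicarboxylate (both C8 epimers) | CC1=C[C@H](OC2=CC(C3SCCCS3)CCC2)C[C@@](C)(C(=O)OC)[C@H]1C(=O)OC | intermediate
15 | dimethyl (1R,2S,3S)-3-[(1R)-2-(1,3-dithian-2-yl)-6-oxocyclohexyl]-1,3-dimethylcyclohex-4-ene-1,2-dicarboxylate (both C8 epimers) | C1CSC(SC1)C2CCCC(=O)[C@H]2[C@]3(C)C=CC[C@@](C)(C(=O)OC)[C@H]3C(=O)OC | intermediate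
16 | dimethyl (1R,2S,3S)-3-[(1R)-2-formyl-6-oxocyclohexyl]-1,3-dimethylcyclohex-4-ene-1,2-dicarboxylate (both C8 epimers) | O=CC1CCCC(=O)[C@H]1[C@]2(C)C=CC[C@@](C)(C(=O)OC)[C@H]2C(=O)OC | intermediate
17 | dimethyl (1R,2S,3S)-3-[(1R)-2-formyl-6-oxocyclohexyl]-1,3-dimethylcyclohexane-1,2-dicarboxylate (both C8 epimers) | O=CC1CCCC(=O)[C@H]1[C@]2(C)CCC[C@@](C)(C(=O)OC)[C@H]2C(=O)OC | intermediate
18 | 2,3-dibromoprop-1-ene | C=C(Br)CBr | starting material
19 | potassium enolate of the formyl group of 17 (C7=C8, O–K) | [K]OC=C1CCCC(=O)[C@H]1[C@]2(C)CCC[C@@](C)(C(=O)OC)[C@H]2C(=O)OC | intermediate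
20 | dimethyl (1R,2S,3S)-3-[(1S)-2-{[(2-bromoprop-2-en-1-yl)oxy]methylidene}-6-oxocyclohexyl]-1,3-dimethylcyclohexane-1,2-dicarboxylate | C=C(Br)COC=C1CCCC(=O)[C@H]1[C@]2(C)CCC[C@@](C)(C(=O)OC)[C@H]2C(=O)OC | intermediate
21 | dimethyl (1R,2S,3S)-3-[(1S,2R)-2-(2-bromoprop-2-en-1-yl)-2-formyl-6-oxocyclohexyl]-1,3-dimethylcyclohexane-1,2-dicarboxylate | C=C(Br)C[C@]1(C=O)CCCC(=O)[C@H]1[C@]2(C)CCC[C@@](C)(C(=O)OC)[C@H]2C(=O)OC | intermediate
22 | dimethyl (1R,2S,3S)-3-[(1S,6R)-6-(2-bromoprop-2-en-1-yl)-6-formyl-2-oxocyclohex-3-en-1-yl]-1,3-dimethylcyclohexane-1,2-dicarboxylate | C=C(Br)C[C@]1(C=O)CC=CC(=O)[C@H]1[C@]2(C)CCC[C@@](C)(C(=O)OC)[C@H]2C(=O)OC | intermediate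
23 | dimethyl (1R,2S,3S)-3-[(1R,2S,5S)-1-formyl-6-methylidene-3-oxobicyclo[3.2.1]octan-2-yl]-1,3-dimethylcyclohexane-1,2-dicarboxylate | C=C1C[C@]2(C=O)C[C@H]1CC(=O)[C@H]2[C@]1(C)CCC[C@@](C)(C(=O)OC)[C@H]1C(=O)OC | intermediate
24 | (1R,2S,3S)-3-[(1R,2S,5S)-1-formyl-6-methylidene-3-oxobicyclo[3.2.1]octan-2-yl]-1,3-dimethylcyclohexane-1,2-dicarboxylic acid (CNP0408869.1) | C=C1C[C@]2(C=O)C[C@H]1CC(=O)[C@H]2[C@]1(C)CCC[C@@](C)(C(=O)O)[C@H]1C(=O)O | target

**Total step count:** 11. **Longest linear sequence:** 10 steps (1, 2, 3, 5, 6, 7, 8, 9, 10, 11).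

**The three steps most likely to fail**

Step 5 (the proposed coupling/Claisen tandem). The risks are β-hydride elimination of the secondary alkoxide on palladium, sulfur binding to the catalyst, a sluggish [3,3] shift against the axial C4 methyl, and a competing chair transition state that would give the C9 epimer. Known-chemistry fallback: setting out from 13, nickel-catalysed triflate-to-iodide exchange (NaI, Ni(cod)2 cat., DMA/THF, rt) gives 2-(3-iodocyclohex-2-en-1-yl)-1,3-dithiane F1. The established copper-catalysed alkenyl iodide–allylic alcohol coupling/Claisen domino with 8 (CuI, 3,4,7,8-tetramethyl-1,10-phenanthroline, Cs2CO3, PhMe, 80 °C then 150 °C) then passes through 14 and comes back to the route at 15.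

Step 8 (allylation at a carbon flanked by a tertiary and a quaternary centre). The risks are slow alkylation and base-induced side reactions such as acylation of the enolate by the neighbouring ester. Fallback: setting out from 17, acid-catalysed acetal exchange with 2-bromoprop-2-en-1-ol (TsOH cat., PhMe, reflux, water removed) gives dimethyl (1R,2S,3S)-3-[(1R)-2-{bis[(2-bromoprop-2-en-1-yl)oxy]methyl}-6-oxocyclohexyl]-1,3-dimethylcyclohexane-1,2-dicarboxylate F2. In the same pot F2 loses one molecule of the alcohol to give enol ether 20, which rearranges [3,3] and comes back to the route at 21.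

Step 10 (radical closure of the bridged ring). The risks are reduction of the vinyl radical before it cyclises and tin hydride addition to the enone. Fallback: setting out from 22, a reductive Heck cyclisation (Pd(OAc)2, PPh3, HCO2Na, Et4NCl, DMF, 80 °C) gives the same product and comes back to the route at 23. β-Hydride elimination is blocked there because it would give a bridgehead alkene. This fallback makes no compound outside the list (F0).

**Further compounds**
F1 | step 5 | 2-(3-iodocyclohex-2-en-1-yl)-1,3-dithiane (racemic) | IC1=CC(C2SCCCS2)CCC1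
F2 | step 8 | dimethyl (1R,2S,3S)-3-[(1R)-2-{bis[(2-bromoprop-2-en-1-yl)oxy]methyl}-6-oxocyclohexyl]-1,3-dimethylcyclohexane-1,2-dicarboxylate (both C8 epimers) | C=C(Br)COC(OCC(Br)=C)C1CCCC(=O)[C@H]1[C@]2(C)CCC[C@@](C)(C(=O)OC)[C@H]2C(=O)OC
F0 | step 10 | none | none
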